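**Strategy.** The synthesis rests on reading the oxepane (C14–C15–C16–C17–C18–O19–C20, numbering in the remark below) as a cyclohexanone with one oxygen inserted. Baeyer–Villiger oxidation of a trans-decalone with its carbonyl at C18 moves the ring-fusion carbon C20 onto O19 with retention. Ring expansion, the C20–O19 bond and the trans ring fusion therefore arise in one operation, and the lactone carbonyl later becomes the gem-dimethyl carbon C18 next to the C17 ketone. The precursor is a decalone from (S)-Wieland–Miescher ketone whose C12 hydroxymethyl and C23 carbinol are both triethylsilyl ethers. A limonene-derived hydroazulene boronate is joined late by stereoinvertive Zweifel olefination.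

Key step: step 11

Remark: skeletal atoms are numbered along the target: hydroazulene C1 (CHMe), C2, C3, C4 and C5 (ring fusion), C6, C7, C8 (carbinol), C9 (CMe2), C10; alkene C10=C11; C12 (CH2); C13 (CH), C14 (CMe), C15, C16, C17 (ketone), C18 (OCMe2), O19, C20 (OCH), C21, C22, C23 (carbinol). TES = SiEt3.

Assumption: centres that are later made trigonal or oxidised (C23 in 5–7, C9 in 31–33, C10 in 44–46, C17 in 22–54) are carried as epimer mixtures and written without configuration; 27 is the commercial cis/trans mixture.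

**Decalin half and key step**

Step 1
Reactants: 1 (S)-Wieland–Miescher ketone
Product: 2 C17-dithiolane of 1
Conditions: HS(CH2)2SH, p-TsOH·H2O (cat.), AcOH, rt
Reagents that add atoms: ethane-1,2-dithiol, SCCS
Why: Thioketalisation takes the conjugated carbonyl selectively because the saturated C13 ketone is shielded by the quaternary C14, and the alkene stays at C18=C20.

Step 2
Reactants: 2 C17-dithiolane of 1
Product: 3 (S)-8a-methyl-3,4,6,7,8,8a-hexahydronaphthalen-1(2H)-one
Conditions: Raney nickel (W-2, deactivated in acetone), EtOH, reflux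
Reagents that add atoms: none
Why: Raney-nickel desulfurisation replaces both C–S bonds by C–H and should leave the hindered ketone and the trisubstituted alkene in place.

Step 3
Reactants: 3 (S)-8a-methyl-3,4,6,7,8,8a-hexahydronaphthalen-1(2H)-one
Product: 5 C23-hydroxy C13-ketone, via potassium enolate 4 (not isolated)
Conditions: KN(SiMe3)2, THF, −78 °C; 2-(phenylsulfonyl)-3-phenyloxaziridine, −78 °C; aq. NH4Cl
Reagents that add atoms: 2-(phenylsulfonyl)-3-phenyloxaziridine, O=S(=O)(N1OC1c1ccccc1)c1ccccc1
Why: Davis enolate hydroxylation; only C23 can be enolised (C14 is quaternary), the oxygen donor spares the alkene, and the C23 configuration is irrelevant because the centre is oxidised in step 5.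

Step 4
Reactants: 5 C23-hydroxy C13-ketone
Product: 7 C13-methylene C23-alcohol, via silyl carbinol 6 (not isolated)
Conditions: Me3SiCH2Li, CeCl3, THF, −78 → 0 °C; then 48% aq. HF, MeCN, rt
Reagents that add atoms: (trimethylsilyl)methyllithium, [Li]C[Si](C)(C)C
Why: Peterson olefination through the organocerium adduct; the small nucleophile adds to the neopentyl ketone without enolisation or α-ketol shift, and acid-induced β-elimination gives the exocyclic methylene.

Step 5
Reactants: 7 C13-methylene C23-alcohol
Product: 8 C13-methylene C23-ketone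
Conditions: Dess–Martin periodinane, NaHCO3, CH2Cl2, 0 °C → rt
Reagents that add atoms: none
Why: Dess–Martin oxidation of the single (allylic) alcohol gives the exocyclic enone under neutral conditions; it is used at once.

Step 6
Reactants: 8 C13-methylene C23-ketone; 9 methylmagnesium bromide
Product: 10 C23 tertiary allylic alcohol
Conditions: MeMgBr, CeCl3, THF, −78 °C; aq. NH4Cl
Reagents that add atoms: methylmagnesium bromide, C[Mg]Br
Why: Cerium-mediated 1,2-addition of the Grignard reagent; the angular C14 methyl blocks its own face of the flattened ring, so methyl enters anti to it and the C23 hydroxyl ends cis to the C14 methyl.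

Step 7
Reactants: 10 C23 tertiary allylic alcohol
Product: 12 C12/C23 diol, via B-alkyl-9-BBN 11 (not isolated)
Conditions: 9-BBN-H, THF, 0 °C → rt; then NaOH, H2O2, 0 °C
Reagents that add atoms: hydrogen peroxide, OO
Why: Hydroboration–oxidation with 9-BBN selects the 1,1-disubstituted alkene over the ring alkene; hydrogen reaches C13 from the face opposite the axial C14 methyl and C23 hydroxyl, which makes the hydroxymethyl group equatorial.

Step 8
Reactants: 12 C12/C23 diol
Product: 13 C12/C23 bis(triethylsilyl) ether
Conditions: Et3SiOTf, 2,6-lutidine, CH2Cl2, −78 → 0 °C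
Reagents that add atoms: triethylsilyl trifluoromethanesulfonate, CC[Si](CC)(CC)OS(=O)(=O)C(F)(F)F
Why: Silyl triflate with a hindered base covers the primary and the hindered tertiary hydroxyl in one operation; masking C23–OH keeps a free alkoxide out of the enolate phosphorylation of step 12.

Step 9
Reactants: 13 C12/C23 bis(triethylsilyl) ether
Product: 15 C18 alcohol of the trans-decalin, via alkylborane 14 (not isolated)
Conditions: BH3·THF, THF, 0 °C → rt; then NaOH, H2O2, 0 °C
Reagents that add atoms: hydrogen peroxide, OO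
Why: Hydroboration–oxidation of the trisubstituted alkene; syn addition anti to the angular methyl puts hydrogen on C20 trans to the C14 methyl and oxygen on the less substituted C18.

Step 10
Reactants: 15 C18 alcohol of the trans-decalin
Product: 16 trans-decalone with C18 ketone, C12–OTES and C23–OTES
Conditions: Dess–Martin periodinane, NaHCO3, CH2Cl2, rt; then DBU (cat.), CH2Cl2, rt
Reagents that add atoms: none
Why: Dess–Martin oxidation gives the ketone; C20 is now α to the carbonyl, so brief base treatment should leave only the more stable trans ring fusion.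

Step 11
Reactants: 16 trans-decalone with C18 ketone, C12–OTES and C23–OTES
Product: 18 trans-fused seven-membered lactone, via Criegee adduct 17 (not isolated)
Conditions: m-CPBA, NaHCO3, CH2Cl2, 0 °C → rt
Reagents that add atoms: 3-chloroperbenzoic acid, OOC(=O)c1cccc(Cl)c1
Why: The peracid adds to the C18 carbonyl to give Criegee adduct 17, and the C20–C18 bond antiperiplanar to the O–O bond migrates to oxygen as the carboxylate leaves. This is a Baeyer–Villiger oxidation of a 2-substituted cyclohexanone, for which migration of the more substituted α-carbon with retention is the rule. The oxepane is not closed by cyclisation but by enlargement of ring B (C14–C18, C20): a suprafacial 1,2-shift turns the six-membered ketone into the seven-membered lactone with O19 between C18 and C20. No stereocentre is created; the C20 configuration, fixed by hydroboration and equilibration, is carried over, so the equatorial C–C bond becomes an equatorial C–O bond. The step needs C20 to migrate in preference to C17, which the secondary-over-primary migratory aptitude secures, and it needs chemoselectivity, which the absence of alkenes, the two silyl ethers and the bicarbonate buffer secure.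

Step 12
Reactants: 18 trans-fused seven-membered lactone
Product: 20 ketene acetal diphenyl phosphate, via potassium enolate 19 (not isolated)
Conditions: KN(SiMe3)2, (PhO)2P(O)Cl, HMPA, THF, −78 °C
Reagents that add atoms: diphenyl phosphorochloridate, O=P(Cl)(Oc1ccccc1)Oc1ccccc1
Why: Lactone enolisation (only C17 carries α-hydrogens) and O-phosphorylation give the ketene acetal phosphate, the usual activation of a lactone for cross-coupling.

Step 13
Reactants: 20 ketene acetal diphenyl phosphate
Product: 21 C18-methyl enol ether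
Conditions: AlMe3, Pd(PPh3)4 (cat.), ClCH2CH2Cl, rt
Reagents that add atoms: trimethylaluminium, C[Al](C)C
Why: Palladium-catalysed cross-coupling of an enol phosphate with trimethylaluminium replaces the phosphate by methyl and leaves the cyclic enol ether C17=C18.

Step 14
Reactants: 21 C18-methyl enol ether
Product: 23 C18 gem-dimethyl oxepan-17-ol, via epoxide 22 (not isolated)
Conditions: dimethyldioxirane, acetone/CH2Cl2, −78 → 0 °C; evaporate; AlMe3, CH2Cl2, −78 → 0 °C
Reagents that add atoms: dimethyldioxirane, CC1(C)OO1; trimethylaluminium, C[Al](C)C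
Why: Epoxidation of the electron-rich enol ether followed by Lewis-acid opening to the oxocarbenium ion and methyl transfer from aluminium to the acetal carbon C18 gives the gem-dimethyl carbon and the C17 carbinol, whose configuration does not matter.

Step 15
Reactants: 23 C18 gem-dimethyl oxepan-17-ol
Product: 24 C12/C17 diol with C23–OTES
Conditions: PPTS (cat.), MeOH/CH2Cl2, 0 °C
Reagents that add atoms: none
Why: Acid-catalysed methanolysis removes the primary silyl ether far faster than the hindered tertiary one, so only C12–OH is freed.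

Step 16
Reactants: 24 C12/C17 diol with C23–OTES
Product: 25 C12 iodide with C17-ol
Conditions: I2, PPh3, imidazole, CH2Cl2, 0 °C → rt
Reagents that add atoms: iodine, II
Why: Appel-type iodination displaces the activated primary oxygen by SN2 while the neopentylic secondary C17–OH stays.

Step 17
Reactants: 25 C12 iodide with C17-ol
Product: 26 C12 iodide with C17–OTES and C23–OTES
Conditions: Et3SiOTf, 2,6-lutidine, CH2Cl2, −78 °C
Reagents that add atoms: triethylsilyl trifluoromethanesulfonate, CC[Si](CC)(CC)OS(=O)(=O)C(F)(F)F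
Why: Silylation of the last hydroxyl removes every acidic proton before the iodine–lithium exchange of step 36.

**Hydroazulene half**

Step 18
Reactants: 27 (4R)-limonene 1,2-oxide
Product: 28 (3R)-6-oxo-3-(prop-1-en-2-yl)heptanal
Conditions: H5IO6, THF/H2O, 0 °C → rt
Reagents that add atoms: water, O
Why: Periodic acid hydrolyses the epoxide and cleaves the glycol (Malaprade cleavage) to the keto aldehyde without touching the isopropenyl group or the stereocentre that becomes C5.

Step 19
Reactants: 28 (3R)-6-oxo-3-(prop-1-en-2-yl)heptanal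
Product: 29 (5S)-2-methyl-5-(prop-1-en-2-yl)cyclopent-1-ene-1-carbaldehyde
Conditions: piperidine (cat.), AcOH (cat.), toluene, 70 °C
Reagents that add atoms: none
Why: Amine-catalysed intramolecular aldol condensation (aldehyde enamine onto the methyl ketone, then dehydration) closes the cyclopentene C4=C8; C5 is not enolisable and is retained.

Step 20
Reactants: 29 (5S)-2-methyl-5-(prop-1-en-2-yl)cyclopent-1-ene-1-carbaldehyde
Product: 30 (3S)-1-methyl-3-(prop-1-en-2-yl)-2-vinylcyclopent-1-ene
Conditions: Ph3PCH3Br, KOt-Bu, THF, 0 °C → rt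
Reagents that add atoms: methyltriphenylphosphonium bromide, C[P+](c1ccccc1)(c1ccccc1)c1ccccc1.[Br-]
Why: Wittig methylenation of the enal supplies the vinyl group (C3) for the later ring closure.

Step 21
Reactants: 30 (3S)-1-methyl-3-(prop-1-en-2-yl)-2-vinylcyclopent-1-ene
Product: 32 primary alcohol at the former isopropenyl group, via B-alkyl-9-BBN 31 (not isolated)
Conditions: 9-BBN-H (1.05 equiv), THF, 0 °C → rt; then NaOH, H2O2, 0 °C
Reagents that add atoms: hydrogen peroxide, OO
Why: Hydroboration–oxidation with 9-BBN takes the 1,1-disubstituted isopropenyl group in preference to the conjugated, less reactive diene; the new C9 centre is removed in step 23.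

Step 22
Reactants: 32 primary alcohol at the former isopropenyl group
Product: 33 α-branched aldehyde
Conditions: Dess–Martin periodinane, NaHCO3, CH2Cl2, 0 °C → rt
Reagents that add atoms: none
Why: Dess–Martin oxidation of the primary alcohol stops at the aldehyde.

Step 23
Reactants: 33 α-branched aldehyde
Product: 35 2-methyl-2-[(1R)-3-methyl-2-vinylcyclopent-2-en-1-yl]propanal, via potassium enolate 34 (not isolated)
Conditions: KOt-Bu, MeI, THF, 0 °C
Reagents that add atoms: iodomethane, CI
Why: Enolate C-methylation of the α-branched aldehyde builds the quaternary gem-dimethyl carbon C9 and erases the C9 stereocentre.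

Step 24
Reactants: 35 2-methyl-2-[(1R)-3-methyl-2-vinylcyclopent-2-en-1-yl]propanal
Product: 36 anti homoallylic alcohol
Conditions: (E)-crotyl-B(Ipc)2 [from (E)-but-2-ene, n-BuLi, KOt-Bu, (−)-Ipc2BOMe, BF3·OEt2], THF, −78 °C; then NaOH, H2O2
Reagents that add atoms: (E)-but-2-ene, C/C=C/C
Why: Brown crotylboration through a chair Zimmerman–Traxler transition state; the (E)-crotyl unit gives the anti adduct and the isopinocampheyl groups derived from (+)-α-pinene choose the aldehyde face, setting C1 as S, while the C10 carbinol is oxidised later.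

Step 25
Reactants: 36 anti homoallylic alcohol
Product: 37 bicyclic dienol
Conditions: second-generation Grubbs catalyst (H2IMes)(PCy3)Cl2Ru=CHPh (5 mol %), CH2Cl2 (0.005 M), 40 °C
Reagents that add atoms: none
Why: Ring-closing metathesis of the two terminal vinyl groups closes the seven-membered ring at C2=C3, helped by the gem-dimethyl group; the tetrasubstituted alkene is inert.

Step 26
Reactants: 37 bicyclic dienol
Product: 38 C4–C8 epoxide
Conditions: m-CPBA, NaHCO3, CH2Cl2, −20 → 0 °C
Reagents that add atoms: 3-chloroperbenzoic acid, OOC(=O)c1cccc(Cl)c1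
Why: Prilezhaev epoxidation takes the more electron-rich tetrasubstituted C4=C8 bond of the diene from the face opposite C9 (the side of H5), which fixes the C8 oxygen cis to H5.

Step 27
Reactants: 38 C4–C8 epoxide
Product: 39 C8 tertiary allylic alcohol with C3=C4
Conditions: i-Bu2AlH (3 equiv), toluene, −78 → 0 °C; aq. Rochelle salt
Reagents that add atoms: none
Why: SN2′ reduction of a vinyl epoxide; aluminium activates the oxirane, the allylic C4–O bond opens and hydride goes to the unhindered terminus C2, leaving the C8 carbinol with its configuration unchanged.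

Step 28
Reactants: 39 C8 tertiary allylic alcohol with C3=C4
Product: 40 cis-fused hydroazulene-8,10-diol
Conditions: H2 (1 atm), [Ir(cod)(PCy3)(py)]PF6 (5 mol %), CH2Cl2, rt
Reagents that add atoms: none
Why: Hydroxyl-directed hydrogenation with Crabtree's catalyst; the allylic C8–OH binds iridium and hydrogen reaches C4 from that face, which is also the less hindered one, giving the cis ring fusion.

Step 29
Reactants: 40 cis-fused hydroazulene-8,10-diol
Product: 41 C10 ketone with C8-ol
Conditions: Dess–Martin periodinane, NaHCO3, CH2Cl2, rt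
Reagents that add atoms: none
Why: Dess–Martin oxidation of the only secondary alcohol; the tertiary alcohol is inert and the neutral medium keeps C1 from epimerising.

Step 30
Reactants: 41 C10 ketone with C8-ol
Product: 42 C10 ketone with C8–OTES
Conditions: Et3SiOTf, 2,6-lutidine, CH2Cl2, −78 °C
Reagents that add atoms: triethylsilyl trifluoromethanesulfonate, CC[Si](CC)(CC)OS(=O)(=O)C(F)(F)F
Why: Low-temperature silylation with a silyl triflate and a hindered pyridine protects the tertiary alcohol without enolising the hindered ketone.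

Step 31
Reactants: 42 C10 ketone with C8–OTES
Product: 43 C10 methylene compound
Conditions: Cp2TiMe2, toluene, 75 °C, dark
Reagents that add atoms: dimethyltitanocene, C[Ti](C)(C1C=CC=C1)C1C=CC=C1
Why: Petasis methylenation; the titanium methylidene formed thermally olefinates hindered, enolisable ketones without base, so C1 is preserved.

Step 32
Reactants: 43 C10 methylene compound
Product: 45 C11 alcohol, via B-alkyl-9-BBN 44 (not isolated)
Conditions: 9-BBN-H, THF, rt; then NaOH, H2O2, 0 °C
Reagents that add atoms: hydrogen peroxide, OO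
Why: Hydroboration–oxidation of the 1,1-disubstituted alkene places oxygen on C11; the C10 centre that forms is removed in step 34.

Step 33
Reactants: 45 C11 alcohol
Product: 46 C11 aldehyde
Conditions: Dess–Martin periodinane, NaHCO3, CH2Cl2, rt
Reagents that add atoms: none
Why: Dess–Martin oxidation of the primary alcohol to the aldehyde.

Step 34
Reactants: 46 C11 aldehyde
Product: 48 (E)-enol triflate, via potassium enolate 47 (not isolated)
Conditions: KN(SiMe3)2, THF, −78 °C; PhNTf2, −78 → 0 °C
Reagents that add atoms: N-phenylbis(trifluoromethanesulfonimide), FC(F)(F)S(=O)(=O)N(c1ccccc1)S(=O)(=O)C(F)(F)F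
Why: Enolate O-sulfonylation; allylic 1,3-strain puts the enolate oxygen on the side of C1, which can turn its hydrogen into the alkene plane, and not on the side of the gem-dimethyl carbon C9, so the (E)-enol triflate should dominate.

Step 35
Reactants: 48 (E)-enol triflate
Product: 49 (E)-alkenyl pinacolboronate
Conditions: B2pin2, PdCl2(PPh3)2 (cat.), PPh3, KOPh, toluene, 50 °C
Reagents that add atoms: bis(pinacolato)diboron, CC1(C)OB(OC1(C)C)B1OC(C)(C)C(C)(C)O1
Why: Miyaura borylation of an alkenyl triflate runs with retention and gives the alkenylboronate with boron cis to C1.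

**Union and end game**

Step 36
Reactants: 26 C12 iodide with C17–OTES and C23–OTES; 49 (E)-alkenyl pinacolboronate
Product: 53 tris(triethylsilyl) ether with the (Z)-C10=C11 alkene, via alkyllithium 50 (not isolated), via boronate complex 51 (not isolated), via iodoboronate 52 (not isolated)
Conditions: t-BuLi (2.1 equiv), Et2O, −78 °C; add 49 in THF, −78 → 0 °C; I2, THF/MeOH, −78 °C; NaOMe, MeOH, −78 °C → rt
Reagents that add atoms: none
Why: Zweifel olefination; the primary alkyllithium from iodine–lithium exchange adds to boron, iodination triggers 1,2-migration of C12 to C11 anti to iodine, and methoxide induces anti elimination of boron and iodide, so the alkene geometry is inverted and C12 ends cis to C9.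

Step 37
Reactants: 53 tris(triethylsilyl) ether with the (Z)-C10=C11 alkene
Product: 54 C8,C17,C23-triol
Conditions: Bu4NF, THF, rt → 45 °C
Reagents that add atoms: none
Why: Fluoride-mediated desilylation removes all three silyl ethers without acid, which spares the strained trisubstituted alkene.

Step 38
Reactants: 54 C8,C17,C23-triol
Product: 55 CNP0157787.1
Conditions: Dess–Martin periodinane, NaHCO3, CH2Cl2, 0 °C → rt
Reagents that add atoms: none
Why: Dess–Martin oxidation of the single secondary alcohol gives the C17 ketone; the two tertiary alcohols and the alkene are inert.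

**Compound list**

1 | (S)-Wieland–Miescher ketone | O=C1CCCC2=CC(=O)CC[C@]12C | starting material
2 | C17-dithiolane of 1 (C13 ketone, C18=C20 alkene) | O=C1CCCC2=CC3(SCCS3)CC[C@]12C | intermediate
3 | (S)-8a-methyl-3,4,6,7,8,8a-hexahydronaphthalen-1(2H)-one | O=C1CCCC2=CCCC[C@]12C | intermediate
4 | potassium enolate of 3 (C13=C23) | [K+].[O-]C1=CCCC2=CCCC[C@]12C | intermediate (not isolated)
5 | C23-hydroxy C13-ketone (C23 epimers) | O=C1C(O)CCC2=CCCC[C@]12C | intermediate
6 | C13 (trimethylsilyl)methyl carbinol, C23-ol (epimers) | C[Si](C)(C)CC1(O)C(O)CCC2=CCCC[C@]12C | intermediate (not isolated)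
7 | C13-methylene C23-alcohol (C23 epimers) | C=C1C(O)CCC2=CCCC[C@]12C | intermediate
8 | C13-methylene C23-ketone | C=C1C(=O)CCC2=CCCC[C@]12C | intermediate
9 | methylmagnesium bromide | C[Mg]Br | starting material
10 | C23 tertiary allylic alcohol (OH cis to the C14 methyl) with C13 methylene | C=C1[C@@](C)(O)CCC2=CCCC[C@]12C | intermediate
11 | C12 B-alkyl-9-borabicyclo[3.3.1]nonane | C1CC2CCCC(C1)B2C[C@@H]1[C@@]2(C)CCCC=C2CC[C@]1(C)O | intermediate (not isolated)
12 | C12/C23 diol (H13 trans to the C14 methyl, C18=C20 alkene) | OC[C@@H]1[C@@]2(C)CCCC=C2CC[C@]1(C)O | intermediate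
13 | C12/C23 bis(triethylsilyl) ether of 12 | CC[Si](CC)(CC)OC[C@@H]1[C@@]2(C)CCCC=C2CC[C@]1(C)O[Si](CC)(CC)CC | intermediate
14 | C18 alkylborane (H20 trans to the C14 methyl) | CC[Si](CC)(CC)OC[C@@H]1[C@@]2(C)CCC[C@@H]([BH2])[C@@H]2CC[C@]1(C)O[Si](CC)(CC)CC | intermediate (not isolated)
15 | C18 alcohol of the trans-decalin | CC[Si](CC)(CC)OC[C@@H]1[C@@]2(C)CCC[C@@H](O)[C@@H]2CC[C@]1(C)O[Si](CC)(CC)CC | intermediate
16 | trans-decalone: C18 ketone, C12–OTES, C23–OTES | CC[Si](CC)(CC)OC[C@@H]1[C@@]2(C)CCCC(=O)[C@@H]2CC[C@]1(C)O[Si](CC)(CC)CC | intermediate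
17 | Criegee adduct of 16 (C18 hemi-perester) | CC[Si](CC)(CC)OC[C@@H]1[C@@]2(C)CCCC(O)(OOC(=O)c3cccc(Cl)c3)[C@@H]2CC[C@]1(C)O[Si](CC)(CC)CC | intermediate (not isolated)
18 | trans-fused seven-membered lactone (C18 carbonyl, O19 on C20) | CC[Si](CC)(CC)OC[C@@H]1[C@@]2(C)CCCC(=O)O[C@@H]2CC[C@]1(C)O[Si](CC)(CC)CC | intermediate
19 | potassium enolate of 18 | [K+].CC[Si](CC)(CC)OC[C@@H]1[C@@]2(C)CCC=C([O-])O[C@@H]2CC[C@]1(C)O[Si](CC)(CC)CC | intermediate (not isolated)
20 | ketene acetal diphenyl phosphate (C17=C18) | CC[Si](CC)(CC)OC[C@@H]1[C@@]2(C)CCC=C(OP(=O)(Oc3ccccc3)Oc3ccccc3)O[C@@H]2CC[C@]1(C)O[Si](CC)(CC)CC | intermediate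
21 | C18-methyl enol ether (C17=C18) | CC[Si](CC)(CC)OC[C@@H]1[C@@]2(C)CCC=C(C)O[C@@H]2CC[C@]1(C)O[Si](CC)(CC)CC | intermediate
22 | C17–C18 epoxide of 21 | CC[Si](CC)(CC)OC[C@@H]1[C@@]2(C)CCC3OC3(C)O[C@@H]2CC[C@]1(C)O[Si](CC)(CC)CC | intermediate (not isolated)
23 | C18 gem-dimethyl oxepan-17-ol (C17 epimers) | CC[Si](CC)(CC)OC[C@@H]1[C@@]2(C)CCC(O)C(C)(C)O[C@@H]2CC[C@]1(C)O[Si](CC)(CC)CC | intermediate
24 | C12/C17 diol with C23–OTES | OC[C@@H]1[C@@]2(C)CCC(O)C(C)(C)O[C@@H]2CC[C@]1(C)O[Si](CC)(CC)CC | intermediate
25 | C12 iodide with C17-ol and C23–OTES | IC[C@@H]1[C@@]2(C)CCC(O)C(C)(C)O[C@@H]2CC[C@]1(C)O[Si](CC)(CC)CC | intermediate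
26 | C12 iodide with C17–OTES and C23–OTES | IC[C@@H]1[C@@]2(C)CCC(O[Si](CC)(CC)CC)C(C)(C)O[C@@H]2CC[C@]1(C)O[Si](CC)(CC)CC | intermediate
27 | (4R)-limonene 1,2-oxide (cis/trans mixture) | CC12OC1C[C@@H](CC2)C(C)=C | starting material
28 | (3R)-6-oxo-3-(prop-1-en-2-yl)heptanal | O=CC[C@@H](CCC(C)=O)C(C)=C | intermediate
29 | (5S)-2-methyl-5-(prop-1-en-2-yl)cyclopent-1-ene-1-carbaldehyde | O=CC1=C(C)CC[C@H]1C(C)=C | intermediate
30 | (3S)-1-methyl-3-(prop-1-en-2-yl)-2-vinylcyclopent-1-ene | C=CC1=C(C)CC[C@H]1C(C)=C | intermediate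
31 | B-alkyl-9-BBN from the isopropenyl group of 30 | C=CC1=C(C)CC[C@H]1C(C)CB1C2CCCC1CCC2 | intermediate (not isolated)
32 | 2-[(1S)-3-methyl-2-vinylcyclopent-2-en-1-yl]propan-1-ol (C9 epimers) | C=CC1=C(C)CC[C@H]1C(C)CO | intermediate
33 | 2-[(1S)-3-methyl-2-vinylcyclopent-2-en-1-yl]propanal (C9 epimers) | C=CC1=C(C)CC[C@H]1C(C)C=O | intermediate
34 | potassium enolate of 33 | [K+].C=CC1=C(C)CC[C@H]1C(C)=C[O-] | intermediate (not isolated)
35 | 2-methyl-2-[(1R)-3-methyl-2-vinylcyclopent-2-en-1-yl]propanal | C=CC1=C(C)CC[C@H]1C(C)(C)C=O | intermediate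
36 | anti homoallylic alcohol (C10 S, C1 S) | C=CC1=C(C)CC[C@H]1C(C)(C)[C@@H](O)[C@@H](C)C=C | intermediate
37 | bicyclic dienol (C2=C3, C4=C8, C10–OH) | C[C@H]1C=CC2=C(C)CC[C@H]2C(C)(C)[C@H]1O | intermediate
38 | C4–C8 epoxide (oxygen cis to H5), C2=C3 | C[C@H]1C=C[C@]23O[C@]3(C)CC[C@H]2C(C)(C)[C@H]1O | intermediate
39 | C8 tertiary allylic alcohol with C3=C4 and C10–OH | C[C@H]1CC=C2[C@](C)(O)CC[C@H]2C(C)(C)[C@H]1O | intermediate
40 | cis-fused hydroazulene-8,10-diol (H4, H5 and C8–OH cis) | C[C@H]1CC[C@@H]2[C@@H](CC[C@@]2(C)O)C(C)(C)[C@H]1O | intermediate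
41 | C10 ketone with C8-ol | C[C@H]1CC[C@@H]2[C@@H](CC[C@@]2(C)O)C(C)(C)C1=O | intermediate
42 | C10 ketone with C8–OTES | C[C@H]1CC[C@@H]2[C@@H](CC[C@@]2(C)O[Si](CC)(CC)CC)C(C)(C)C1=O | intermediate
43 | C10 methylene compound | C[C@H]1CC[C@@H]2[C@@H](CC[C@@]2(C)O[Si](CC)(CC)CC)C(C)(C)C1=C | intermediate
44 | C11 B-alkyl-9-BBN | C[C@H]1CC[C@@H]2[C@@H](CC[C@@]2(C)O[Si](CC)(CC)CC)C(C)(C)C1CB1C2CCCC1CCC2 | intermediate (not isolated)
45 | C11 alcohol (C10 epimers) | C[C@H]1CC[C@@H]2[C@@H](CC[C@@]2(C)O[Si](CC)(CC)CC)C(C)(C)C1CO | intermediate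
46 | C11 aldehyde (C10 epimers) | C[C@H]1CC[C@@H]2[C@@H](CC[C@@]2(C)O[Si](CC)(CC)CC)C(C)(C)C1C=O | intermediate
47 | potassium (E)-enolate of 46 | [K+].C[C@H]1CC[C@@H]2[C@@H](CC[C@@]2(C)O[Si](CC)(CC)CC)C(C)(C)/C1=C/[O-] | intermediate (not isolated)
48 | (E)-enol triflate (OTf cis to C1) | C[C@H]1CC[C@@H]2[C@@H](CC[C@@]2(C)O[Si](CC)(CC)CC)C(C)(C)/C1=C/OS(=O)(=O)C(F)(F)F | intermediate
49 | (E)-alkenyl pinacolboronate (boron cis to C1) | C[C@H]1CC[C@@H]2[C@@H](CC[C@@]2(C)O[Si](CC)(CC)CC)C(C)(C)/C1=C/B3OC(C)(C)C(C)(C)O3 | intermediate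
50 | C12 alkyllithium from 26 | [Li]C[C@@H]1[C@@]2(C)CCC(O[Si](CC)(CC)CC)C(C)(C)O[C@@H]2CC[C@]1(C)O[Si](CC)(CC)CC | intermediate (not isolated)
51 | lithium alkyl(alkenyl)pinacolboronate | [Li+].C[C@H]1CC[C@@H]2[C@@H](CC[C@@]2(C)O[Si](CC)(CC)CC)C(C)(C)/C1=C/[B-]3(OC(C)(C)C(C)(C)O3)C[C@@H]1[C@@]2(C)CCC(O[Si](CC)(CC)CC)C(C)(C)O[C@@H]2CC[C@]1(C)O[Si](CC)(CC)CC | intermediate (not isolated)
52 | β-iodo boronic ester (C10–I, C11–B; relative configuration from anti addition) | C[C@H]1CC[C@@H]2[C@@H](CC[C@@]2(C)O[Si](CC)(CC)CC)C(C)(C)C1(I)C(B3OC(C)(C)C(C)(C)O3)C[C@@H]1[C@@]2(C)CCC(O[Si](CC)(CC)CC)C(C)(C)O[C@@H]2CC[C@]1(C)O[Si](CC)(CC)CC | intermediate (not isolated)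
53 | tris(triethylsilyl) ether of 54 with the (Z)-C10=C11 alkene | C[C@H]1CC[C@@H]2[C@@H](CC[C@@]2(C)O[Si](CC)(CC)CC)C(C)(C)/C1=C\C[C@@H]1[C@@]2(C)CCC(O[Si](CC)(CC)CC)C(C)(C)O[C@@H]2CC[C@]1(C)O[Si](CC)(CC)CC | intermediate
54 | C8,C17,C23-triol (C17 epimers) | C[C@H]1CC[C@@H]2[C@@H](CC[C@@]2(C)O)C(C)(C)/C1=C\C[C@@H]1[C@@]2(C)CCC(O)C(C)(C)O[C@@H]2CC[C@]1(C)O | intermediate
55 | CNP0157787.1 | C[C@H]1CC[C@@H]2[C@@H](CC[C@@]2(C)O)C(C)(C)/C1=C\C[C@@H]1[C@@]2(C)CCC(=O)C(C)(C)O[C@@H]2CC[C@]1(C)O | target

**Step count and risk**

Total steps: 38. Longest linear sequence: 21 steps (steps 18–38, from 27); the decalin chain runs 20 steps (steps 1–17 and 36–38).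

Steps most likely to fail:

1. Step 36 (fragment union). Iodine–lithium exchange and boronate formation between two crowded fragments may be incomplete (protonation of the alkyllithium, slow complexation at the hindered alkenylboron), and ionisation at the tertiary C10–I bond before elimination would erode the stereospecificity. The fallback sets out from 49 and 26 and comes back at 53. Boronate 49 is treated with Br2 at −78 °C and then NaOMe/MeOH; anti addition followed by anti elimination gives, with inversion, the (Z)-alkenyl bromide F1. F1 and 26 are then joined by nickel-catalysed reductive cross-electrophile coupling (NiCl2·glyme, 4,4′-di-tert-butyl-2,2′-bipyridine, Zn, DMA), which keeps the alkene geometry and needs no organolithium.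

2. Step 27 (SN2′ opening). Hydride may attack an oxirane carbon directly, or the Lewis-acidic aluminium may set off a pinacol-type shift. The fallback sets out from 37 and comes back at 40. Diimide (2-nitrobenzenesulfonylhydrazide, Et3N) reduces only the disubstituted C2=C3 bond and gives the tetrasubstituted-alkene alcohol F2. Hydroboration–oxidation of F2 (BH3·THF; NaOH, H2O2) adds hydrogen to C4 and oxygen to C8 syn and from the face opposite C9, giving 40; the price is a less certain choice between C8 and C4 for boron.

3. Step 34 (enolate trapping). Geometric control in the triflation may be incomplete. The fallback sets out from 46 and comes back at 53, and makes both isomers converge. The isomers are separated; the minor (Z)-enol triflate F3 is borylated as in step 35 to the (Z)-alkenyl pinacolboronate F4. F4 is combined with the alkyllithium from 26 and the boronate complex is treated with PhSeCl and then m-CPBA, the syn-elimination variant of the Zweifel olefination, which proceeds with retention and so also places C12 cis to C9.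

Further compounds
F1 | step 36 | (Z)-alkenyl bromide (bromine cis to C9), C8–OTES | C[C@H]1CC[C@@H]2[C@@H](CC[C@@]2(C)O[Si](CC)(CC)CC)C(C)(C)/C1=C\Br
F2 | step 27 | bicyclic alcohol with C4=C8 alkene and saturated C2–C3, C10–OH | C[C@H]1CCC2=C(C)CC[C@H]2C(C)(C)[C@H]1O
F3 | step 34 | (Z)-enol triflate (OTf cis to C9) | C[C@H]1CC[C@@H]2[C@@H](CC[C@@]2(C)O[Si](CC)(CC)CC)C(C)(C)/C1=C\OS(=O)(=O)C(F)(F)F
F4 | step 34 | (Z)-alkenyl pinacolboronate (boron cis to C9) | C[C@H]1CC[C@@H]2[C@@H](CC[C@@]2(C)O[Si](CC)(CC)CC)C(C)(C)/C1=C\B3OC(C)(C)C(C)(C)O3
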